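**Retrosynthetic overview**

1. Locants used below: chain C1 (ester carbonyl) to C13 (CH bonded to the ring); ring C1' (CMe2), C2' (CH2), C3' (C=O), C4'H=C5'(CH3), C6' (CH stereocentre, bonded to C13).
2. Key disconnection, three components in one pot: the C11–C12 bond and the C11–CH3 bond are cut together. This gives the C1–C11 1,1-dibromide (C10H=C11Br2), the ring-bearing (E)-alkenylstannane (C12, C13 and the cyclohexenone ring) and Me2Zn.
3. Enabling feature: besides its double bond to C10, C11 carries two carbon groups, CH3 cis to C9 and C12 of the C12=C13 vinylene trans to C9. They map on the cis and trans bromines of the dibromide, of which the one trans to C9 reacts first. The C6'–H, γ to the C3' ketone through C4'=C5', is base-labile, so the union is run under neutral palladium conditions.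
4. Stannane: hydrostannation of the C12≡C13 alkyne; C3' ketone by allylic oxidation; alkyne from the aldehyde of a Johnson–Claisen ester whose C6' centre comes by chirality transfer from a CBS-derived (R)-allylic alcohol. Dibromide: three Wittig extensions of fumaraldehyde mono(dimethyl acetal), then dibromo-olefination.
5. Rings: the single carbocycle is already present in the starting cyclohexenone; no ring is formed during the route.

Key step: step 11

Assumption: 2,4,4-trimethylcyclohex-2-en-1-one, (2E)-4,4-dimethoxybut-2-enal and the phosphorus, tin, zinc and palladium reagents named are taken as purchasable; all polyene steps are run under argon in dim light.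

Step 1
Reactants: 1 2,4,4-trimethylcyclohex-2-en-1-one
Product: 2 (1R)-2,4,4-trimethylcyclohex-2-en-1-ol
Conditions: (S)-2-methyl-CBS-oxazaborolidine (10 mol %), BH3·SMe2 (0.7 equiv), THF, −20 °C; MeOH, then aq. NH4Cl
Reagents that add atoms: none
Why: Corey–Bakshi–Shibata reduction: the (S)-oxazaborolidine–borane complex binds the ketone anti to its larger 2-methylalkenyl arm and should deliver hydride to the face that gives the (R)-carbinol, the same sense in which acetophenone gives (R)-1-phenylethanol; this carbinol centre is the source of all later chirality.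

Step 2
Reactants: 2 (1R)-2,4,4-trimethylcyclohex-2-en-1-ol
Product: 3 ethyl 2-[(1S)-2,6,6-trimethylcyclohex-2-en-1-yl]acetate
Conditions: MeC(OEt)3 (6 equiv), EtCO2H (5 mol %), 140 °C, EtOH distilled off
Reagents that add atoms: triethyl orthoacetate CC(OCC)(OCC)OCC
Why: Johnson–Claisen rearrangement: the mixed ketene acetal formed on the allylic oxygen undergoes a [3,3] shift that is necessarily suprafacial on the ring, so the new C–C bond at the neopentyl-type alkene carbon forms on the face that carried oxygen and the (R)-carbinol configuration is relayed into the (S)-configured side-chain carbon (the later C6'), while the alkene moves to the position required in the target.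

Step 3
Reactants: 3 ethyl 2-[(1S)-2,6,6-trimethylcyclohex-2-en-1-yl]acetate
Product: 4 2-[(1S)-2,6,6-trimethylcyclohex-2-en-1-yl]acetaldehyde
Conditions: i-Bu2AlH (1.05 equiv), CH2Cl2, −78 °C; aq. Rochelle salt
Reagents that add atoms: none
Why: DIBAL-H partial reduction of an ester: the tetrahedral aluminium hemiacetal is stable at −78 °C and collapses to the aldehyde only on work-up; the stereocentre is β to the carbonyl group and cannot enolise.

Step 4
Reactants: 4 2-[(1S)-2,6,6-trimethylcyclohex-2-en-1-yl]acetaldehyde
Product: 6 (6R)-6-ethynyl-1,5,5-trimethylcyclohex-1-ene, via enol nonaflate 5 (not isolated)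
Conditions: C4F9SO2F (1.2 equiv), phosphazene base P2-Et (2.3 equiv), DMF, 0 °C → rt
Reagents that add atoms: none
Why: Alkenyl nonaflate route from an enolisable aldehyde to a terminal alkyne: the phosphazene base forms the enolate, which is O-sulfonylated to 5, and a second equivalent of base removes the vinylic proton with loss of nonaflate (E2), while the allylic C–H of the stereocentre is far too weakly acidic to be touched (the descriptor changes to R only because ethynyl outranks the CMe2 carbon).

Step 5
Reactants: 6 (6R)-6-ethynyl-1,5,5-trimethylcyclohex-1-ene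
Product: 7 (4R)-4-ethynyl-3,5,5-trimethylcyclohex-2-en-1-one
Conditions: CrO3 (12 equiv), 3,5-dimethylpyrazole (12 equiv), CH2Cl2, −20 °C
Reagents that add atoms: chromium trioxide O=[Cr](=O)=O
Why: Allylic oxidation with the CrO3·3,5-dimethylpyrazole complex: the ring CH2 next to the trisubstituted alkene is converted into the enone carbonyl as in α-ionone-type cyclohexenes, the tertiary C–H of the stereocentre being shielded by the gem-dimethyl carbon on one side and the ring methyl group on the other, and the base-free medium leaves the now γ-acidic stereocentre configurationally intact.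

Step 6
Reactants: 7 (4R)-4-ethynyl-3,5,5-trimethylcyclohex-2-en-1-one
Product: 8 (4S)-3,5,5-trimethyl-4-[(E)-2-(tributylstannyl)ethenyl]cyclohex-2-en-1-one
Conditions: Bu3SnH (1.1 equiv), PdCl2(PPh3)2 (2 mol %), THF, 0 °C → rt; chromatography on neutral alumina
Reagents that add atoms: tributyltin hydride CCCC[SnH](CCCC)CCCC
Why: Pd-catalysed syn-hydrostannation of a terminal alkyne: the crowded propargylic carbon steers tin to the terminal carbon and syn addition gives the (E)-alkenylstannane under neutral conditions that spare the enone and its γ-stereocentre.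

Step 7
Reactants: 9 (2E)-4,4-dimethoxybut-2-enal
Product: 11 methyl (2E,4E)-2-methyl-6-oxohexa-2,4-dienoate, via dimethyl acetal 10 (not isolated)
Conditions: Ph3P=C(Me)CO2Me (1.1 equiv), CH2Cl2, 0 °C → rt; then 1 M aq. HCl, THF, rt
Reagents that add atoms: methyl 2-(triphenylphosphoranylidene)propanoate COC(=O)C(C)=P(c1ccccc1)(c1ccccc1)c1ccccc1; water O
Why: Wittig reaction with a stabilised α-methyl ylide, E-selective, followed by acid hydrolysis of the dimethyl acetal during work-up.

Step 8
Reactants: 11 methyl (2E,4E)-2-methyl-6-oxohexa-2,4-dienoate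
Product: 12 methyl (2E,4E,6E)-2,7-dimethyl-8-oxoocta-2,4,6-trienoate
Conditions: Ph3P=C(Me)CHO (1.2 equiv), toluene, 80 °C
Reagents that add atoms: 2-(triphenylphosphoranylidene)propanal CC(C=O)=P(c1ccccc1)(c1ccccc1)c1ccccc1
Why: Wittig reaction with the stabilised formyl ylide, E-selective; the α-methyl enal formed is less electrophilic than the dienal 11, so a second homologation should not compete.

Step 9
Reactants: 12 methyl (2E,4E,6E)-2,7-dimethyl-8-oxoocta-2,4,6-trienoate
Product: 14 methyl (2E,4E,6E,8E)-2,7-dimethyl-10-oxodeca-2,4,6,8-tetraenoate, via dioxolane 13 (not isolated)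
Conditions: (1,3-dioxolan-2-ylmethyl)triphenylphosphonium bromide (1.5 equiv), LiOMe (1.6 equiv), DMF, 80 °C; then 1 M aq. HCl, THF, rt
Reagents that add atoms: (1,3-dioxolan-2-ylmethyl)triphenylphosphonium bromide [Br-].C1COC(C[P+](c2ccccc2)(c2ccccc2)c2ccccc2)O1; water O
Why: Wittig two-carbon homologation with the dioxolanylmethyl ylide and acetal hydrolysis: the acid step also equilibrates the Z/E mixture of 13 to the conjugated (E)-enal, and LiOMe is degenerate towards the methyl ester.

Step 10
Reactants: 14 methyl (2E,4E,6E,8E)-2,7-dimethyl-10-oxodeca-2,4,6,8-tetraenoate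
Product: 15 methyl (2E,4E,6E,8E)-11,11-dibromo-2,7-dimethylundeca-2,4,6,8,10-pentaenoate
Conditions: CBr4 (2 equiv), PPh3 (2 equiv), Zn dust (2 equiv), CH2Cl2, rt, 12 h; then 14, 0 °C → rt
Reagents that add atoms: carbon tetrabromide BrC(Br)(Br)Br
Why: Ramirez dibromo-olefination (first stage of the Corey–Fuchs sequence) with the preformed ylide Ph3P=CBr2; zinc consumes the dibromophosphorane so that neither bromine nor acid reaches the polyene.

Step 11
Reactants: 8 (4S)-3,5,5-trimethyl-4-[(E)-2-(tributylstannyl)ethenyl]cyclohex-2-en-1-one; 15 methyl (2E,4E,6E,8E)-11,11-dibromo-2,7-dimethylundeca-2,4,6,8,10-pentaenoate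
Product: 17 methyl (2E,4E,6E,8E,10E,12E)-2,7,11-trimethyl-13-[(1S)-2,6,6-trimethyl-4-oxocyclohex-2-en-1-yl]trideca-2,4,6,8,10,12-hexaenoate, via (10Z)-bromide 16 (not isolated)
Conditions: 8 (1.05 equiv), 15 (1.0 equiv), Pd2(dba)3 (2.5 mol %), tri(2-furyl)phosphine (15 mol %), toluene, 80 °C; then 23 °C, Pd(P(t-Bu)3)2 (5 mol %), Me2Zn (3 equiv), THF, 23 °C
Reagents that add atoms: dimethylzinc C[Zn]C
Why: Zerovalent palladium inserts selectively into the C11–Br bond of 15 that is trans to C9 (cis to H-10, the less hindered one); tin-to-palladium transmetallation of 8 and reductive elimination then form the C11–C12 bond with retention at both alkenes to give the (10Z)-bromide 16, whose remaining, more hindered C11–Br bond is engaged by Pd(P(t-Bu)3)2 and methylated by Me2Zn with retention, so that the bond between the two fragments, the C11 methyl group and the 10E geometry are all set in one flask from three components. The closest known reaction types are the trans-selective Stille mono-coupling of 1,1-dibromo-1-alkenes with alkenylstannanes and the one-pot Pd-catalysed trans-selective alkenylation/methylation of 1,1-dibromo-1-alkenes with organozincs that delivers (1E)-2-methyl-1,3-dienes. No ring is closed and no stereocentre is created; the 12E geometry is carried in from 8 and the 10E geometry follows from the order of the two substitutions. The step needs site selectivity between the two bromines, which the steric difference between cis-H and cis-C9 and the weakly donating furylphosphine in non-polar toluene should secure (this medium also disfavours HBr loss from 16 to an enyne), and it needs retention in the methylation, which the bulky monoligating P(t-Bu)3 should secure by outrunning isomerisation of the 2-palladadiene. The conditions are neutral throughout, so the base-labile C6' stereocentre and the methyl ester are untouched, and Me2Zn does not add to the enone or the ester without a further catalyst.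

**Compound list**

1 | 2,4,4-trimethylcyclohex-2-en-1-one | CC1=CC(C)(C)CCC1=O | starting material
2 | (1R)-2,4,4-trimethylcyclohex-2-en-1-ol | O[C@H]1C(C)=CC(C)(C)CC1 | intermediate
3 | ethyl 2-[(1S)-2,6,6-trimethylcyclohex-2-en-1-yl]acetate | CCOC(=O)C[C@@H]1C(C)=CCCC1(C)C | intermediate
4 | 2-[(1S)-2,6,6-trimethylcyclohex-2-en-1-yl]acetaldehyde | O=CC[C@@H]1C(C)=CCCC1(C)C | intermediate
5 | 2-[(1S)-2,6,6-trimethylcyclohex-2-en-1-yl]ethenyl nonafluorobutane-1-sulfonate (E/Z mixture) | FC(F)(F)C(F)(F)C(F)(F)C(F)(F)S(=O)(=O)OC=C[C@@H]1C(C)=CCCC1(C)C | intermediate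
6 | (6R)-6-ethynyl-1,5,5-trimethylcyclohex-1-ene | C#C[C@@H]1C(C)=CCCC1(C)C | intermediate
7 | (4R)-4-ethynyl-3,5,5-trimethylcyclohex-2-en-1-one | C#C[C@@H]1C(C)=CC(=O)CC1(C)C | intermediate
8 | (4S)-3,5,5-trimethyl-4-[(E)-2-(tributylstannyl)ethenyl]cyclohex-2-en-1-one | CCCC[Sn](CCCC)(CCCC)/C=C/[C@@H]1C(C)=CC(=O)CC1(C)C | intermediate
9 | (2E)-4,4-dimethoxybut-2-enal (fumaraldehyde mono(dimethyl acetal)) | COC(OC)/C=C/C=O | starting material
10 | methyl (2E,4E)-6,6-dimethoxy-2-methylhexa-2,4-dienoate | COC(=O)/C(C)=C/C=C/C(OC)OC | intermediate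
11 | methyl (2E,4E)-2-methyl-6-oxohexa-2,4-dienoate | COC(=O)/C(C)=C/C=C/C=O | intermediate
12 | methyl (2E,4E,6E)-2,7-dimethyl-8-oxoocta-2,4,6-trienoate | COC(=O)/C(C)=C/C=C/C=C(C)/C=O | intermediate
13 | methyl (2E,4E,6E)-9-(1,3-dioxolan-2-yl)-2,7-dimethylnona-2,4,6,8-tetraenoate (8E/8Z mixture) | COC(=O)/C(C)=C/C=C/C=C(C)/C=CC1OCCO1 | intermediate
14 | methyl (2E,4E,6E,8E)-2,7-dimethyl-10-oxodeca-2,4,6,8-tetraenoate | COC(=O)/C(C)=C/C=C/C=C(C)/C=C/C=O | intermediate
15 | methyl (2E,4E,6E,8E)-11,11-dibromo-2,7-dimethylundeca-2,4,6,8,10-pentaenoate | COC(=O)/C(C)=C/C=C/C=C(C)/C=C/C=C(Br)Br | intermediate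
16 | methyl (2E,4E,6E,8E,10Z,12E)-11-bromo-2,7-dimethyl-13-[(1S)-2,6,6-trimethyl-4-oxocyclohex-2-en-1-yl]trideca-2,4,6,8,10,12-hexaenoate | COC(=O)/C(C)=C/C=C/C=C(C)/C=C/C=C(Br)/C=C/[C@@H]1C(C)=CC(=O)CC1(C)C | intermediate
17 | methyl (2E,4E,6E,8E,10E,12E)-2,7,11-trimethyl-13-[(1S)-2,6,6-trimethyl-4-oxocyclohex-2-en-1-yl]trideca-2,4,6,8,10,12-hexaenoate | COC(=O)/C(C)=C/C=C/C=C(C)/C=C/C=C(C)/C=C/[C@@H]1C(C)=CC(=O)CC1(C)C | target

**Step count and risks**

Total step count: 11. Longest linear sequence: 7 steps (steps 1–6 and 11); the chain arm is 4 steps (7–10) before the union.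

The three steps most likely to fail:

Step 11. What may go wrong: erosion of site selectivity between the two C–Br bonds, loss of HBr from the intermediate monobromide, or ligand cross-talk between the two palladium catalysts that lets the methyl transfer proceed with partial inversion at C10=C11. Fallback, a two-partner Stille union with the methyl group already in place; it sets out from 12 and comes back to the route at 17. Wittig reaction of 12 with the ylide from (but-2-yn-1-yl)triphenylphosphonium bromide (NaN(SiMe3)2, THF, −78 °C, then iodine-catalysed equilibration of the new double bond) should give the enyne methyl (2E,4E,6E,8E)-2,7-dimethyldodeca-2,4,6,8-tetraen-10-ynoate F1. Syn-hydrozirconation with Cp2Zr(H)Cl (THF, rt), which places zirconium on the less hindered, methyl-bearing alkyne carbon, should give the alkenylzirconocene chloride methyl (2E,4E,6E,8E,10E)-11-[chlorobis(cyclopentadienyl)zirconio]-2,7-dimethyldodeca-2,4,6,8,10-pentaenoate F2, which is not isolated but treated with iodine to give the iodide methyl (2E,4E,6E,8E,10E)-11-iodo-2,7-dimethyldodeca-2,4,6,8,10-pentaenoate F3. Stille coupling of F3 with 8 (Pd2(dba)3, AsPh3, NMP, rt), with retention at both alkenes, should then give 17.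

Step 5. What may go wrong: hydrogen abstraction at the doubly activated (allylic and propargylic) C–H of the stereocentre instead of the ring CH2, leading to rearranged or over-oxidised material and loss of configuration. Fallback, oxygen brought in through the alkene and moved by 1,3-transposition instead of C–H oxidation; it sets out from 6 and comes back at 7. Epoxidation of the ring alkene (3-chloroperoxybenzoic acid, NaHCO3, CH2Cl2, 0 °C) should give the epoxide (2R)-2-ethynyl-1,3,3-trimethyl-7-oxabicyclo[4.1.0]heptane F4 (either epoxide face serves). Opening at the less substituted epoxide carbon with PhSeNa (from PhSeSePh and NaBH4, EtOH) should give the hydroxy selenide (2R)-2-ethynyl-1,3,3-trimethyl-6-(phenylselanyl)cyclohexan-1-ol F5. Oxidation with H2O2 (THF, 0 °C → rt) gives the selenoxide (2R)-2-ethynyl-1,3,3-trimethyl-6-(phenylseleninyl)cyclohexan-1-ol F6, which is not isolated and syn-eliminates away from the carbinol carbon to the tertiary allylic alcohol (6R)-6-ethynyl-1,5,5-trimethylcyclohex-2-en-1-ol F7. Babler–Dauben oxidative transposition with pyridinium chlorochromate, [C5H5NH][CrO3Cl], in CH2Cl2 should then deliver 7.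

Step 4. What may go wrong: aldol self-condensation of the aldehyde under the strong base, or incomplete elimination of the alkenyl nonaflate. Fallback, the side chain built one carbon at a time, bypassing steps 2–4; it sets out from 2 and comes back at 6. O-Alkylation of 2 with Bu3SnCH2I (KH, THF) should give the stannylmethyl ether tributyl({[(1R)-2,4,4-trimethylcyclohex-2-en-1-yl]oxy}methyl)stannane F8. Tin–lithium exchange (n-BuLi, THF, −78 °C) triggers the suprafacial [2,3]-Wittig–Still rearrangement to [(1S)-2,6,6-trimethylcyclohex-2-en-1-yl]methanol F9. Dess–Martin oxidation (CH2Cl2, NaHCO3) should give (1S)-2,6,6-trimethylcyclohex-2-ene-1-carbaldehyde F10, and Colvin homologation with lithium trimethylsilyldiazomethane (THF, −78 °C → rt), chosen to spare the epimerisable formyl-bearing carbon, should give 6.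

Further compounds
F1 | step 11 | methyl (2E,4E,6E,8E)-2,7-dimethyldodeca-2,4,6,8-tetraen-10-ynoate | COC(=O)/C(C)=C/C=C/C=C(C)/C=C/C#CC
F2 | step 11 | methyl (2E,4E,6E,8E,10E)-11-[chlorobis(cyclopentadienyl)zirconio]-2,7-dimethyldodeca-2,4,6,8,10-pentaenoate | COC(=O)/C(C)=C/C=C/C=C(C)/C=C/C=C(C)/[Zr](Cl)(C1C=CC=C1)C1C=CC=C1
F3 | step 11 | methyl (2E,4E,6E,8E,10E)-11-iodo-2,7-dimethyldodeca-2,4,6,8,10-pentaenoate | COC(=O)/C(C)=C/C=C/C=C(C)/C=C/C=C(C)/I
F4 | step 5 | (2R)-2-ethynyl-1,3,3-trimethyl-7-oxabicyclo[4.1.0]heptane (both epoxide faces) | C#C[C@@H]1C2(C)OC2CCC1(C)C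
F5 | step 5 | (2R)-2-ethynyl-1,3,3-trimethyl-6-(phenylselanyl)cyclohexan-1-ol | C#C[C@@H]1C(C)(O)C([Se]c2ccccc2)CCC1(C)C
F6 | step 5 | (2R)-2-ethynyl-1,3,3-trimethyl-6-(phenylseleninyl)cyclohexan-1-ol | C#C[C@@H]1C(C)(O)C([Se](=O)c2ccccc2)CCC1(C)C
F7 | step 5 | (6R)-6-ethynyl-1,5,5-trimethylcyclohex-2-en-1-ol | C#C[C@@H]1C(C)(O)C=CCC1(C)C
F8 | step 4 | tributyl({[(1R)-2,4,4-trimethylcyclohex-2-en-1-yl]oxy}methyl)stannane | CCCC[Sn](CCCC)(CCCC)CO[C@H]1C(C)=CC(C)(C)CC1
F9 | step 4 | [(1S)-2,6,6-trimethylcyclohex-2-en-1-yl]methanol | OC[C@@H]1C(C)=CCCC1(C)C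
F10 | step 4 | (1S)-2,6,6-trimethylcyclohex-2-ene-1-carbaldehyde | O=C[C@@H]1C(C)=CCCC1(C)C
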